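(The numbers of this flask are made up, and the outcome is calculated.)

Divide the monomer in chains by the chains begun: the asked length is the ratio of these two amounts. Spring and summer share one recipe but for the time.

- spring: free monomer 0.035 M (fed, over 40 s); initiator 0.88 mM; time 4.0 h
- summer: free monomer 0.035 M (fed, over 40 s); initiator 0.88 mM; time 1.0 h

    free monomer + initiator → living end + monomer in chains (k1 = 180 /M/min)
    free monomer + living end → monomer in chains + living end, rate k2*[living end]*[free monomer] (k2 = 71 /M/min)
    monomer in chains + living end → free monomer + living end, rate k3*[living end] as long as [monomer in chains] is above zero (k3 = 0.22 /min)
    initiator → spent initiator (k4 = 0.38 /min)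
    free monomer → uncatalysed product (k5 = 0.0035 /min)

- which of the two ends with the longer chains by the average number of monomer units in a chain (chains begun, living or dead) ("neither" if they lie within 10%) (spring / summer / neither)
- average number of monomer units in a chain (chains begun, living or dead) at the end, spring
- average number of monomer units in a chain (chains begun, living or dead) at the end, summer

- the average divides the monomer in chains by the number of chains begun, living and dead together
- run time (spring): 4.0 h

This reckoning replaces the free monomer rising through the feed by its mean, half the charge. Initiator then begins chains at 3.15 /min, faster than its decay at 0.38 /min, so a share of 89.2% of its charge begins chains, 0.785 mM. These living ends take up free monomer at a pseudo-first-order 0.0558 /min, faster than the uncatalysed route at 0.0035 /min. This reckoning therefore rests free monomer at 8.33% of its charge: the floor, which is the return from chains divided by both ways out.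

For spring, the reckoning puts uncatalysed product at 12.4%, monomer in chains at 79.3%, and the length at 35.3. For summer, it leaves 2.62% of the charge above the floor and puts uncatalysed product at 7.01%, monomer in chains at 82.0%, and the length at 36.6. The verdict of this reckoning is neither.

The forecast says neither, with 37 (35 to 39) for spring and 38 (36 to 40) for summer. Its ground: “Living ends never die, so the chain count then stays fixed.” It counts about 0.75 mM of chains where this reckoning counts 0.785 mM.

The simulation gives neither, with 36.7 for spring and 37.9 for summer.

Spring's free monomer stands at 8.31% after 4.00 h, against the floor of 8.33%. The neighbour flask is spring with 0.0088 M of free monomer. The same reckoning starts chains from 67.6% of the initiator, 0.595 mM. It puts the floor at 32.5% of that flask's charge and uncatalysed product at 32.5%. Monomer in chains then comes to 35.0% in this reckoning, a length of 5.18. That flask ends with free monomer at 32.6%, uncatalysed product at 31.9%, monomer in chains at 35.5% and a length of 4.99.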